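Monday's run and violet look nearly the same: both stand at 100 °C with 3.0 mM of Zb, and violet carries 20 mM of Za against 13 mM. Zb comes back unchanged from its step, so the step is taken here as pseudo-first-order in Za, and on that assumption percentages of the charge do not feel the larger charge. Violet should then follow Monday's curve, but it is read later, at 2.5 d against 40.0 h.

| flask | Za | Zb | temperature | remark | time |
|---|---|---|---|---|---|
| Monday's | 13 mM | 3 mM | 100 °C | run made earlier |  |
| violet | 20 mM | 3.0 mM | 100 °C |  | 2.5 d |
| green | 20 mM | 0.80 mM | 100 °C |  | 2.5 d |
| red | 20 mM | 3.0 mM | 80 °C |  | 2.5 d |
| teal | 20 mM | 0.80 mM | 80 °C |  | 2.5 d |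

- Monday's (time / h: Zc / %): 10.0: 66; 20.0: 75; 25.0: 70; 40.0: 58

(each reading ± 1.5 percentage points)

- what was read earlier has a scatter of 1.5 percentage points, one standard deviation
- reactions considered so far: Za + Zb -> Zb + Zc; Zc -> Zd
- the earlier runs do not show what temperature does; that part of a forecast is a guess
- no earlier run changes the charge of Zb; that part of a forecast is a guess

- ranking by amount of Zc, in percent of the Za charged, from high to low, at 2.5 d (violet / green / red / teal)
- the amount of Zc, in percent of the Za charged of the flask you put first, at 2.5 d
- the amount of Zc, in percent of the Za charged of the flask you put last, at 2.5 d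

Monday's Zc stands at 75% at 20.0 h and falls to 58% at 40.0 h. In logarithms, that fall is 0.112 of a power of ten. So the time for one power of ten, as read off these two scattered readings, the decade time of Zc, is 179 h. Violet runs 20.0 h past Monday's last reading, which costs another 0.112 of a power of ten. The reckoning here therefore puts violet at 44.9%, with the scatter of 1.5 percentage points on the readings behind it. The other flasks change Zb or the temperature, which no earlier run tests, so they stay guesses.

The forecast gives red > green > violet > teal, with 72% for the first and 36% for the last, and has “violet is then about 41%”, where the reckoning here gives 44.9%.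

The flasks give red > teal > green > violet, with 87.7% in red and 43.7% in violet.

    Za + Zb → Zb + Zc (k = 43.0 M⁻¹ h⁻¹, Ea = 53.0 kJ mol⁻¹)
    Zc → Zd (k = 0.0160 h⁻¹, Ea = 120 kJ mol⁻¹)
    (constants at 100 °C)

The same decade time of 179 h, run backwards from Monday's last reading, places violet read at 25 h at 70.3%. That flask holds 72.0% as Zc, 1.7 points more, with 3.98% of Za still there and 24.0% as Zd.

(The numbers in the tables are calculated on assumed constants.)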